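**A small charge.** A small charge of J, in the summer run, ends with 57 % of it as Z, while the larger charge of the midnight run ends with 43 %, so the share falls as the charge grows.

| flask | J | X | remark | time |
|---|---|---|---|---|
| summer | 0.034 M | 1.7 mM (held) | run made earlier |  |
| midnight | 0.075 M | 1.7 mM (held) | run made earlier |  |
| flask | 0.050 M | 1.7 mM (held) |  | 4.0 min |

| run | time / min | Z / % |
|---|---|---|
| summer | 0.833 | 28 |
| summer | 1.50 | 43 |
| summer | 2.50 | 52 |
| summer | 3.00 | 58 |
| summer | 4.00 | 57 |
| midnight | 0.333 | 7 |
| midnight | 1.00 | 16 |
| midnight | 2.00 | 31 |
| midnight | 3.00 | 42 |
| midnight | 4.00 | 43 |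

(each reading ± 1.5 percentage points)

- the earlier runs were read with a standard deviation of 1.5 percentage points
- at the start none of X is in solution
- L is what X becomes in solution

- gamma: doubling the transfer coefficient of X, all else as stated
- beta: doubling the saturation concentration of X, all else as stated

1. how much Z there is at 4.0 min, in percent of the J charged
2. concentration of L in solution at 25 s, in percent of saturation
3. the change that raises the amount of Z at 4.0 min, in percent of the J charged most ("none" if none brings more than 2 percentage points) (gamma / beta / none)
4. amount of Z at 4.0 min, in percent of the J charged, after gamma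

**Fastest rung.** The midnight run makes Z at 15.8 mM min⁻¹ up to its first reading. At that rate, X entering the solution would reach saturation in 6.47 s, which is shorter than 25 s and far shorter than the 4.00 min of the midnight run. So I take L as made about as fast as it is used (a quasi-steady state), with J taking up what enters.

**Minutes rung.** In the summer run, Z moves from 58 % to 57 % over the last interval, less than the scatter of 1.5 percentage points. I read this as a stall. I suppose that J also leaves by a route of its own, which grows with J while the uptake of L levels off. The loss ratio, J not found as Z divided by Z, should then climb in a straight line with the charge.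

**The line.** From the last readings, the loss ratio reads 0.754 in the summer run and 1.33 in the midnight run. The loss slope, its climb per unit of J charged, reads 13.9 M⁻¹. For this flask I reckon a ratio of 0.977, hence 50.6 % as Z.

**The forecast.** It gives 51 % (47 % to 55 %), close to my figure, and 15 % of saturation (6 % to 32 %). It names beta as the best change and gives 66 % after gamma (56 % to 78 %). One of its grounds is that “L reaches a low quasi-steady level quickly”.

**The result.** The flask gives 51.9 % and 17.6 % of saturation. Beta, the best change, gains 15 points against 10 points for gamma, and gamma gives 62.2 %.

    X ⇌ L, rate k1*(csat - [L]) (kL = 0.151 s⁻¹)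
    J + L → Z (k = 18.7 M⁻¹ s⁻¹)
    2 L → G (k = 5.63 M⁻¹ s⁻¹)
    J → D (k = 0.00705 s⁻¹)
    J + Z → E (k = 0.0172 M⁻¹ s⁻¹)

**Next flask.** This flask's loss ratio comes out at 0.927 against my 0.977, with 0.36 % of its J left at 4.00 min. The same slope, carried to the neighbour flask with 0.12 M of J, gives a ratio of 1.95 and so 33.9 % as Z. That flask, at 4.00 min, holds 59.1 % as D and 34.5 % as Z.

The readings were generated by integration for an exercise, and the scatter is random.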